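The cyclohexane ring (elemane numbering, C5–C10) is read as a Diels–Alder adduct: bonds C5–C10 and C8–C9 join the methacrylate carbons C9=C10 to the diene C5=C6–C7=C8 of a masked ortho-benzoquinone, made in the same flask by oxidative dearomatisation of methyl homovanillate. One operation turns the flat arene into a bicyclo[2.2.2]octenone that fixes C5, C8 and the quaternary C10 (methyl cis to C4). The keto-ketal bridge C4–C15 is the latent handle: Baeyer–Villiger cleavage of C15–C8 later delivers the C8 oxygen and the C4–C15 acid arm, while the C6=C7 bond and the homovanillate side chain become the trans-lactone.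

Key step: step 1

Remark on numbering: ring C5–C6–C7–C8–C9–C10; C14 is the methyl and C1(=C2) the vinyl on C10; C4(=C3)–C15 is the arm on C5; C11(=C13)–C12 is the arm on C7. β is the face of the C10 methyl, α the opposite face.
Remark on chirality: the cycloaddition gives a racemate, so compounds 4 to 10 are racemic and their SMILES show the enantiomer that step 7 carries on.

Step 1
Reactants: 1 methyl homovanillate; 2 methyl methacrylate
Product: 4 rac-bicyclo[2.2.2]octenone diester, via masked ortho-benzoquinone 3 (not isolated)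
Conditions: PhI(OAc)2 (1.2 equiv), MeOH, 2 (20 equiv), slow addition of 1, 0 °C → rt
Reagents that add atoms: methanol, CO
Why: PhI(OAc)2 oxidises phenol 1 in methanol to the 6,6-dimethoxycyclohexa-2,4-dienone 3, whose diene C5=C6–C7=C8 adds methyl methacrylate in an intermolecular Diels–Alder reaction; this tandem oxidative ketalisation/cycloaddition of masked ortho-benzoquinones with acrylic dienophiles is the known reaction type. The ring C5–C6–C7–C8–C9–C10 is closed as a [4+2] cycloaddition, the keto-ketal unit C4–C15 becoming the third bridge of a bicyclo[2.2.2]octenone. Regioselectivity follows the known orientation of these dienones: the substituted dienophile carbon C10 bonds to C5 (the diene terminus next to the ketone) and the CH2 carbon C9 bonds to C8 (next to the ketal). C5 and C8 are bridgeheads and are therefore fixed cis by the bridge; C10 is set by the endo rule, the ester lying under the C6=C7 bridge and the methyl pointing to the keto-ketal bridge, which places the methyl cis and the future vinyl carbon C1 trans to C4. The step needs chemoselectivity against dimerisation of 3, secured by slow addition of 1 into a large excess of 2, and it gives the racemate.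

Step 2
Reactants: 4 rac-bicyclo[2.2.2]octenone diester
Product: 6 rac-acyloin diol, via triol ketal 5 (not isolated)
Conditions: LiAlH4, THF, 0 °C → rt; then 1 M HCl, THF, rt
Reagents that add atoms: water, O
Why: Hydride reduction takes the bridge ketone and both esters (the hindered tertiary one included) to alcohols while the ketal survives, and acid hydrolysis of the ketal then unveils the C15 ketone, so the carbonyl has moved from C4 to C15; the C4 carbinol is an inconsequential epimer mixture because step 3 removes it.

Step 3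
Reactants: 6 rac-acyloin diol
Product: 7 rac-keto diol
Conditions: SmI2 (3 equiv), THF/MeOH, −78 °C
Reagents that add atoms: none
Why: SmI2 cleaves the C–O bond alpha to the ketone (reductive deoxygenation of an alpha-hydroxy ketone through the ketyl and the samarium enolate), leaving the C15 ketone between C4H2 and the bridgehead C8.

Step 4
Reactants: 7 rac-keto diol
Product: 8 rac-bis(triethylsilyl) ketone
Conditions: Et3SiCl, imidazole, CH2Cl2, 0 °C
Reagents that add atoms: chlorotriethylsilane, CC[Si](Cl)(CC)CC
Why: Silylation of the two primary alcohols (C1 and C12) gives ethers that can later be removed in the presence of a secondary TBS ether.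

Step 5
Reactants: 8 rac-bis(triethylsilyl) ketone
Product: 9 rac-bridged lactone
Conditions: Me3SiOOSiMe3, TMSOTf (10 mol %), CH2Cl2, −40 °C
Reagents that add atoms: bis(trimethylsilyl) peroxide, C[Si](C)(C)OO[Si](C)(C)C
Why: In this Baeyer–Villiger oxidation the secondary, allylic bridgehead C8 migrates in preference to the C4 methylene and with retention, so the new C8–O bond is β (cis to the C5 arm), and the nucleophilic silyl peroxide does not epoxidise the trisubstituted C6=C7 bond.

Step 6
Reactants: 9 rac-bridged lactone
Product: 10 rac-allylic alcohol PMB ester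
Conditions: 4-MeOC6H4CH2OH (5 equiv), Cs2CO3 (0.2 equiv), THF, rt
Reagents that add atoms: 4-methoxybenzyl alcohol, COc1ccc(CO)cc1
Why: Base-catalysed alcoholysis (transesterification) opens the strained bridged seven-membered lactone to the acid-labile PMB ester of C15 and the free 8β allylic alcohol, the liberated alkoxide regenerating the nucleophile.

Step 7
Reactants: 10 rac-allylic alcohol PMB ester
Product: 11 enantiopure C8 silyl ether
Conditions: Ti(OiPr)4, L-(+)-diisopropyl tartrate, t-BuOOH (0.6 equiv), 4 Å MS, CH2Cl2, −20 °C; work-up; then TBSOTf, 2,6-lutidine, CH2Cl2, −78 °C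
Reagents that add atoms: tert-butyldimethylsilyl triflate, CC(C)(C)[Si](C)(C)OS(=O)(=O)C(F)(F)F
Why: Sharpless kinetic resolution: with L-(+)-tartrate the (S)-carbinol enantiomer is epoxidised faster (oxygen delivered syn to the titanium-bound hydroxyl), so the (R)-carbinol needed here remains, is silylated in the same flask, and is separated from the silylated epoxide of the other enantiomer.

Step 8
Reactants: 11 enantiopure C8 silyl ether
Product: 13 C6 alcohol, via alkylborane 12 (not isolated)
Conditions: BH3·THF, THF, 0 °C → rt; then 30% H2O2, pH 7 phosphate buffer, MeOH, 0 °C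
Reagents that add atoms: hydrogen peroxide, OO
Why: Hydroboration–oxidation puts boron on the less substituted C6 and adds B and H syn from the α face, anti to the pseudo-axial 8β-silyloxy group and the 5β arm, which sets 6α-OH and 7α-H (C7 arm β, trans to O6) in one event; the neutral oxidation avoids lactonisation onto the C15 ester.

Step 9
Reactants: 13 C6 alcohol
Product: 14 triol
Conditions: HF·pyridine, pyridine, THF, 0 °C
Reagents that add atoms: none
Why: Selective desilylation: the primary triethylsilyl ethers are cleaved much faster than the hindered secondary TBS ether on O8.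

Step 10
Reactants: 14 triol
Product: 16 lactone aldehyde, via lactol aldehyde 15 (not isolated)
Conditions: TEMPO (20 mol %), PhI(OAc)2 (3.5 equiv), CH2Cl2, rt
Reagents that add atoms: none
Why: The oxoammonium oxidation touches only primary alcohols: the C12 aldehyde is trapped by the 6α-hydroxyl and the lactol is oxidised on to the trans-fused γ-lactone (oxidative lactonisation), the neopentyl C1 alcohol stops at the aldehyde, and the silylated O8 cannot compete for C12.

Step 11
Reactants: 16 lactone aldehyde
Product: 17 vinyl lactone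
Conditions: Ph3PCH3Br, KN(SiMe3)2, THF, −78 → 0 °C
Reagents that add atoms: methyltriphenylphosphonium bromide, C[P+](c1ccccc1)(c1ccccc1)c1ccccc1.[Br-]
Why: Wittig methylenation of the non-enolisable neopentyl aldehyde is far faster than any reaction of the ylide with the lactone or the ester and creates the C1=C2 vinyl group.

Step 12
Reactants: 17 vinyl lactone
Product: 20 bis-methylene lactone ester, via bis-Mannich base 18 (not isolated), via bis-ammonium iodide 19 (not isolated)
Conditions: LiN(iPr)2 (2.5 equiv), THF, −78 °C; CH2=NMe2 I, −78 °C → rt; then MeI, MeOH; then aq NaHCO3, EtOAc, rt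
Reagents that add atoms: N,N-dimethylmethyleneiminium iodide (Eschenmoser salt), C=[N+](C)C.[I-]
Why: Both CH2 groups alpha to a carbonyl (C11 of the lactone, C4 of the ester) are aminomethylated through their lithium enolates (Mannich reaction), and quaternisation followed by Hofmann-type elimination gives the two exocyclic methylenes C13 and C3 at once without touching a stereocentre.

Step 13
Reactants: 20 bis-methylene lactone ester
Product: 21 C8 alcohol
Conditions: HF·pyridine, THF, 0 °C → rt
Reagents that add atoms: none
Why: Fluoride-mediated desilylation under buffered acidic conditions frees the 8β-hydroxyl and is tolerated by the two Michael acceptors and the PMB ester.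

Step 14
Reactants: 21 C8 alcohol; 22 angelic acid
Product: 23 angelate PMB ester
Conditions: PPh3, DIAD, toluene, 0 °C → rt
Reagents that add atoms: none
Why: Mitsunobu esterification: the axial 8β-alcohol, activated as its oxyphosphonium salt, is displaced by angelate with inversion (SN2) to the equatorial 8α-ester, and the neutral conditions should preserve the Z geometry of the angelate.

Step 15
Reactants: 23 angelate PMB ester
Product: 24 CNP0256928.3
Conditions: CF3CO2H, anisole, CH2Cl2, 0 °C
Reagents that add atoms: none
Why: Acidolysis of the 4-methoxybenzyl ester (loss of the benzylic cation, trapped by anisole) liberates the acrylic acid without affecting the angelate, the α-methylene lactone or the vinyl group.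

Compound list
1 | methyl 2-(4-hydroxy-3-methoxyphenyl)acetate (methyl homovanillate) | COC(=O)Cc1ccc(O)c(OC)c1 | starting material
2 | methyl methacrylate | C=C(C)C(=O)OC | starting material
3 | masked ortho-benzoquinone: 6,6-dimethoxy-4-(2-methoxy-2-oxoethyl)cyclohexa-2,4-dien-1-one | COC(=O)CC1=CC(OC)(OC)C(=O)C=C1 | intermediate (not isolated)
4 | rac-bicyclo[2.2.2]octenone diester: methyl 8,8-dimethoxy-5-(2-methoxy-2-oxoethyl)-2-methyl-7-oxobicyclo[2.2.2]oct-5-ene-2-carboxylate; ester endo (under the C5=C6 bridge), methyl toward the keto-ketal bridge; elemane labels: C4 ketone, C15 ketal, C10 CO2Me α and CH3 β | COC(=O)[C@]1(C)C[C@H]2C(OC)(OC)C(=O)[C@@H]1C=C2CC(=O)OC | intermediate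
5 | triol ketal: as 4 with C4–OH (epimer mixture), C1H2OH and C12H2OH; C15 dimethyl ketal kept | OC[C@]1(C)C[C@H]2C(OC)(OC)C(O)[C@@H]1C=C2CCO | intermediate (not isolated)
6 | rac-acyloin diol: bicyclo[2.2.2]octenone with C15 ketone, C4–OH (epimer mixture), C1H2OH α on C10, C12H2OH on the C7 arm | OC[C@]1(C)C[C@H]2C(=O)C(O)[C@@H]1C=C2CCO | intermediate
7 | rac-keto diol: as 6 with C4H2 | OC[C@]1(C)C[C@H]2C(=O)C[C@@H]1C=C2CCO | intermediate
8 | rac-bis(triethylsilyl) ketone: 7 with both primary alcohols as Et3Si ethers | CC[Si](CC)(CC)OC[C@]1(C)C[C@H]2C(=O)C[C@@H]1C=C2CCO[Si](CC)(CC)CC | intermediate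
9 | rac-bridged lactone: 2-oxabicyclo[3.2.2]non-6-en-3-one; O inserted between C15 and C8, C8–O β | CC[Si](CC)(CC)OC[C@]1(C)C[C@H]2OC(=O)C[C@@H]1C=C2CCO[Si](CC)(CC)CC | intermediate
10 | rac-allylic alcohol PMB ester: cyclohexene C6=C7; 8β-OH; 5β-CH2CO2PMB; C10 CH3 β and CH2OSiEt3 α; C7–CH2CH2OSiEt3 | CC[Si](CC)(CC)OC[C@]1(C)C[C@@H](O)C(CCO[Si](CC)(CC)CC)=C[C@H]1CC(=O)OCc2ccc(OC)cc2 | intermediate
11 | enantiopure C8 silyl ether: 10 as the single (R)-carbinol enantiomer, 8β-OTBS | CC[Si](CC)(CC)OC[C@]1(C)C[C@@H](O[Si](C)(C)C(C)(C)C)C(CCO[Si](CC)(CC)CC)=C[C@H]1CC(=O)OCc2ccc(OC)cc2 | intermediate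
12 | alkylborane: BH2 on C6 α, H on C7 α | CC[Si](CC)(CC)OC[C@]1(C)C[C@@H](O[Si](C)(C)C(C)(C)C)[C@@H](CCO[Si](CC)(CC)CC)[C@H](B)[C@H]1CC(=O)OCc2ccc(OC)cc2 | intermediate (not isolated)
13 | C6 alcohol: 6α-OH, 7β-CH2CH2OSiEt3, 8β-OTBS, 5β-CH2CO2PMB | CC[Si](CC)(CC)OC[C@]1(C)C[C@@H](O[Si](C)(C)C(C)(C)C)[C@@H](CCO[Si](CC)(CC)CC)[C@H](O)[C@H]1CC(=O)OCc2ccc(OC)cc2 | intermediate
14 | triol: 13 with C1–OH and C12–OH free | OC[C@]1(C)C[C@@H](O[Si](C)(C)C(C)(C)C)[C@@H](CCO)[C@H](O)[C@H]1CC(=O)OCc2ccc(OC)cc2 | intermediate
15 | lactol aldehyde: C12 lactol on O6 (anomer mixture), C1 aldehyde | O=C[C@]1(C)C[C@@H](O[Si](C)(C)C(C)(C)C)[C@H]2CC(O)O[C@@H]2[C@H]1CC(=O)OCc3ccc(OC)cc3 | intermediate (not isolated)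
16 | lactone aldehyde: trans-fused 6α,12-γ-lactone, C10–CHO α | O=C[C@]1(C)C[C@@H](O[Si](C)(C)C(C)(C)C)[C@H]2CC(=O)O[C@@H]2[C@H]1CC(=O)OCc3ccc(OC)cc3 | intermediate
17 | vinyl lactone: C10 vinyl α | C=C[C@]1(C)C[C@@H](O[Si](C)(C)C(C)(C)C)[C@H]2CC(=O)O[C@@H]2[C@H]1CC(=O)OCc3ccc(OC)cc3 | intermediate
18 | bis-Mannich base: CH2NMe2 on C11 and on C4 (epimer mixtures) | C=C[C@]1(C)C[C@@H](O[Si](C)(C)C(C)(C)C)[C@H]2C(CN(C)C)C(=O)O[C@@H]2[C@H]1C(CN(C)C)C(=O)OCc3ccc(OC)cc3 | intermediate (not isolated)
19 | bis-ammonium iodide: the bis(trimethylammonium) diiodide of 18 | C=C[C@]1(C)C[C@@H](O[Si](C)(C)C(C)(C)C)[C@H]2C(C[N+](C)(C)C)C(=O)O[C@@H]2[C@H]1C(C[N+](C)(C)C)C(=O)OCc3ccc(OC)cc3.[I-].[I-] | intermediate (not isolated)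
20 | bis-methylene lactone ester: α-methylene lactone and PMB 2-substituted acrylate, 8β-OTBS | C=C[C@]1(C)C[C@@H](O[Si](C)(C)C(C)(C)C)[C@H]2C(=C)C(=O)O[C@@H]2[C@H]1C(=C)C(=O)OCc3ccc(OC)cc3 | intermediate
21 | C8 alcohol: 20 with free 8β-OH | C=C[C@]1(C)C[C@@H](O)[C@H]2C(=C)C(=O)O[C@@H]2[C@H]1C(=C)C(=O)OCc3ccc(OC)cc3 | intermediate
22 | angelic acid, (Z)-2-methylbut-2-enoic acid | C/C=C(/C)C(=O)O | starting material
23 | angelate PMB ester: 8α-angelate, 4-methoxybenzyl ester of the target | C=C[C@]1(C)C[C@H](OC(=O)/C(C)=C\C)[C@H]2C(=C)C(=O)O[C@@H]2[C@H]1C(=C)C(=O)OCc3ccc(OC)cc3 | intermediate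
24 | CNP0256928.3: 8α-angeloyloxy-elema-1,3,11(13)-trien-15-oic acid 6α,12-olide | C=C[C@]1(C)C[C@H](OC(=O)/C(C)=C\C)[C@H]2C(=C)C(=O)O[C@@H]2[C@H]1C(=C)C(=O)O | target

Total step count: 15. Longest linear sequence: 15 steps (from 1; 2 and 22 are commercial).

Steps most likely to fail:

Step 7. The selectivity factor of the tartrate-controlled epoxidation may be low for a ring allylic alcohol, so the recovered carbinol would not reach full enantiopurity at a useful conversion. Fallback: resolve 10 instead by acyl-transfer kinetic resolution with a chiral isothiourea (benzotetramisole, (i-PrCO)2O, i-Pr2NEt, CHCl3, 0 °C), using the catalyst enantiomer that acylates the (S)-carbinol. The unreacted (R)-carbinol of 10 is then silylated (TBSOTf, 2,6-lutidine) and rejoins the route at 11. This sets out from 10 and makes no new compound on the way (F0).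

Step 8. Borane may add with poor facial selectivity (attack syn to the silyloxy group through the other half-chair), or the ester may be partly reduced. Fallback from 11: epoxidation with mCPBA (NaHCO3, CH2Cl2, 0 °C) anti to the allylic silyl ether gives the 6α,7α-epoxide F1. Cp2TiCl (trivalent titanium, made from Cp2TiCl2 and Zn) with 1,4-cyclohexadiene in THF then opens it homolytically at C7, and hydrogen-atom transfer to the tertiary radical from the α face returns the route at 13.

Step 14. Elimination toward C7 or C9 may compete with substitution at the hindered secondary centre, or the angelate geometry may erode. Fallback from 21: ClCH2SO2Cl, pyridine, CH2Cl2, 0 °C gives the 8β-chloromethanesulfonate F2. Displacement with caesium angelate (from 22 and Cs2CO3; 18-crown-6, toluene, 60 °C) inverts C8 and rejoins the route at 23.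

Further compounds
F0 | step 7 | none | none
F1 | step 8 | 6α,7α-epoxide of 11 | CC[Si](CC)(CC)OC[C@]1(C)C[C@@H](O[Si](C)(C)C(C)(C)C)[C@]2(CCO[Si](CC)(CC)CC)O[C@@H]2[C@H]1CC(=O)OCc3ccc(OC)cc3
F2 | step 14 | 8β-chloromethanesulfonate of 21 | C=C[C@]1(C)C[C@@H](OS(=O)(=O)CCl)[C@H]2C(=C)C(=O)O[C@@H]2[C@H]1C(=C)C(=O)OCc3ccc(OC)cc3
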